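**Retrosynthetic overview**
1. The target comes from global acidolysis of a tetra-tert-butyl ester / tertiary silyl ether; the ester C–O bond joins the citrate C-3 carboxyl (as acyl fluoride) to tri-tert-butyl (2S,3R)-isocitrate, itself made from L-malic acid by Fráter–Seebach allylation and alkene cleavage.
2. The γ-lactone (the only ring of the target, formed second) comes from lactonisation of an (S)-allylic alcohol obtained by CBS reduction of an (E)-enone.
3. The enone comes from the key C7–C8 bond: boron aldol addition of a core methyl ketone to (4Z,7Z)-trideca-4,7-dienal, then dehydration.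
4. The methyl ketone comes from D-malic acid: Fráter–Seebach allylation (lactone C-3), pivalaldehyde dioxolanone (temporary ring, formed first), self-regenerating alkylation with tert-butyl bromoacetate (carbinol centre), Wacker oxidation.
5. The dienal comes from a Z-selective Wittig reaction of a (Z)-non-3-enyl ylide with methyl 4-oxobutanoate.

Assumption: the SMILES is read as (3S,5S)-lactone, (R)-carbinol carbon, (1S,2R)-isocitrate unit and (1E,5Z,8Z)-trienyl chain; D- and L-malic acid, (Z)-non-3-en-1-ol, methyl 4-oxobutanoate, allyl bromide and tert-butyl bromoacetate are taken as commercial.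

Abbreviations used in the step lines (full names are in the compound list): Dx = (2R,4R)-4-(2-tert-butoxy-2-oxoethyl)-2-tert-butyl-5-oxo-1,3-dioxolan-4-yl; Lac = (3S,5S)-2-oxo-5-[(1E,5Z,8Z)-tetradeca-1,5,8-trien-1-yl]oxolan-3-yl.

**Side chain**

Step 1
Reactants: 1 (3Z)-non-3-en-1-ol
Product: 2 (3Z)-1-iodonon-3-ene
Conditions: PPh3, I2, imidazole, CH2Cl2, 0 °C → rt
Reagents that add atoms: iodine, II
Why: Appel-type iodination replaces the primary hydroxyl by SN2 and leaves the Z alkene untouched.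

Step 2
Reactants: 2 (3Z)-1-iodonon-3-ene
Product: 3 [(3Z)-non-3-en-1-yl]triphenylphosphonium iodide
Conditions: PPh3, MeCN, reflux
Reagents that add atoms: triphenylphosphine, c1ccc(cc1)P(c1ccccc1)c1ccccc1
Why: SN2 quaternisation of the phosphine by a primary iodide gives the Wittig salt.

Step 3
Reactants: 3 [(3Z)-non-3-en-1-yl]triphenylphosphonium iodide; 4 methyl 4-oxobutanoate
Product: 6 methyl (4Z,7Z)-trideca-4,7-dienoate, via phosphorus ylide 5 (not isolated)
Conditions: NaN(SiMe3)2, THF, −78 °C; then 4, −78 °C → rt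
Reagents that add atoms: none
Why: Wittig olefination of a non-stabilised ylide under lithium-free conditions gives the new C4=C5 alkene Z through the kinetic cis-oxaphosphetane, completing the skipped Z,Z-diene.

Step 4
Reactants: 6 methyl (4Z,7Z)-trideca-4,7-dienoate
Product: 7 (4Z,7Z)-trideca-4,7-dien-1-ol
Conditions: LiAlH4, Et2O, 0 °C; Na2SO4·10H2O quench
Reagents that add atoms: none
Why: hydride reduction of the ester to the primary alcohol does not touch isolated alkenes.

Step 5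
Reactants: 7 (4Z,7Z)-trideca-4,7-dien-1-ol
Product: 8 (4Z,7Z)-trideca-4,7-dienal
Conditions: Dess–Martin periodinane, CH2Cl2, 0 °C → rt
Reagents that add atoms: none
Why: Dess–Martin oxidation stops at the aldehyde under nearly neutral conditions, so the skipped diene does not migrate.

**Isocitrate unit**

Step 6
Reactants: 9 (S)-malic acid
Product: 10 di-tert-butyl (2S)-2-hydroxybutanedioate
Conditions: O-tert-butyl-N,N'-diisopropylisourea (4 equiv), THF, rt → 40 °C
Reagents that add atoms: O-tert-butyl-N,N'-diisopropylisourea, CC(C)NC(=NC(C)C)OC(C)(C)C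
Why: isourea esterification transfers tert-butyl only to the carboxylic acids under neutral conditions, leaving the secondary OH and the stereocentre untouched.

Step 7
Reactants: 10 di-tert-butyl (2S)-2-hydroxybutanedioate; 11 allyl bromide
Product: 13 di-tert-butyl (2S,3R)-2-hydroxy-3-(prop-2-en-1-yl)butanedioate, via dilithium alkoxide-enolate 12 (not isolated)
Conditions: LiN(SiMe3)2 (2.2 equiv), THF, −78 → −20 °C; then 11, −78 → −5 °C; AcOH quench
Reagents that add atoms: none
Why: Fráter–Seebach alkylation: the chelated dianion is allylated anti to the C-2 substituent, setting C-3 as R (threo, about 9:1, minor isomer removed by chromatography).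

Step 8
Reactants: 13 di-tert-butyl (2S,3R)-2-hydroxy-3-(prop-2-en-1-yl)butanedioate
Product: 14 di-tert-butyl (2S,3R)-2-[(tert-butyldimethylsilyl)oxy]-3-(prop-2-en-1-yl)butanedioate
Conditions: TBSCl, imidazole, DMF, rt
Reagents that add atoms: tert-butyldimethylsilyl chloride, CC(C)(C)[Si](C)(C)Cl
Why: silylation masks the secondary alcohol, which would otherwise be oxidised in the next step.

Step 9
Reactants: 14 di-tert-butyl (2S,3R)-2-[(tert-butyldimethylsilyl)oxy]-3-(prop-2-en-1-yl)butanedioate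
Product: 15 (3R,4S)-3,4-bis(tert-butoxycarbonyl)-4-[(tert-butyldimethylsilyl)oxy]butanoic acid
Conditions: RuCl3·xH2O (3 mol %), NaIO4 (4.1 equiv), CCl4/MeCN/H2O, rt
Reagents that add atoms: sodium periodate, [Na+].[O-]I(=O)(=O)=O; water, O
Why: Sharpless oxidative cleavage with RuO4 made in the flask turns the terminal alkene into the acid with one carbon less; esters, silyl ether and both stereocentres survive.

Step 10
Reactants: 15 (3R,4S)-3,4-bis(tert-butoxycarbonyl)-4-[(tert-butyldimethylsilyl)oxy]butanoic acid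
Product: 16 tri-tert-butyl (1S,2R)-1-[(tert-butyldimethylsilyl)oxy]propane-1,2,3-tricarboxylate
Conditions: O-tert-butyl-N,N'-diisopropylisourea (2 equiv), CH2Cl2, rt → 40 °C
Reagents that add atoms: O-tert-butyl-N,N'-diisopropylisourea, CC(C)NC(=NC(C)C)OC(C)(C)C
Why: neutral isourea esterification gives the third tert-butyl ester without epimerising the acidic C–H centres.

Step 11
Reactants: 16 tri-tert-butyl (1S,2R)-1-[(tert-butyldimethylsilyl)oxy]propane-1,2,3-tricarboxylate
Product: 17 tri-tert-butyl (1S,2R)-1-hydroxypropane-1,2,3-tricarboxylate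
Conditions: HF·pyridine, pyridine, THF, 0 °C → rt
Reagents that add atoms: none
Why: buffered fluoride desilylation frees the alcohol; tert-butyl esters resist both acidolysis under these conditions and lactonisation.

**Core**

Step 12
Reactants: 18 (R)-malic acid
Product: 19 diethyl (2R)-2-hydroxybutanedioate
Conditions: EtOH, H2SO4 (cat.), reflux
Reagents that add atoms: ethanol, CCO
Why: Fischer esterification of both acids leaves the carbinol centre untouched.

Step 13
Reactants: 19 diethyl (2R)-2-hydroxybutanedioate; 11 allyl bromide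
Product: 21 diethyl (2R,3S)-2-hydroxy-3-(prop-2-en-1-yl)butanedioate, via dilithium alkoxide-enolate 20 (not isolated)
Conditions: LiN(i-Pr)2 (2.2 equiv), THF, −78 → −20 °C; then 11, −78 → −5 °C; AcOH quench
Reagents that add atoms: none
Why: Fráter–Seebach alkylation in the enantiomeric series gives the threo (2R,3S) product (about 92:8), which fixes the future lactone C-3 as S.

Step 14
Reactants: 21 diethyl (2R,3S)-2-hydroxy-3-(prop-2-en-1-yl)butanedioate
Product: 22 (2R,3S)-2-hydroxy-3-(prop-2-en-1-yl)butanedioic acid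
Conditions: KOH (2.5 equiv), THF/H2O, 0 °C → rt; then HCl to pH 1
Reagents that add atoms: potassium hydroxide, [K+].[OH-]
Why: saponification at or below room temperature frees both acids without epimerising the α-centre.

Step 15
Reactants: 22 (2R,3S)-2-hydroxy-3-(prop-2-en-1-yl)butanedioic acid
Product: 23 (2S)-2-[(2R,4R)-2-tert-butyl-5-oxo-1,3-dioxolan-4-yl]pent-4-enoic acid
Conditions: t-BuCHO, TsOH·H2O (cat.), H2SO4 (cat.), pentane, reflux, Dean–Stark; recrystallise
Reagents that add atoms: pivalaldehyde, CC(C)(C)C=O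
Why: Seebach acetalisation of the α-hydroxy acid closes the five-membered dioxolanone, and thermodynamic control places tert-butyl and side chain cis, setting the acetal carbon as R.

Step 16
Reactants: 23 (2S)-2-[(2R,4R)-2-tert-butyl-5-oxo-1,3-dioxolan-4-yl]pent-4-enoic acid; 24 tert-butyl bromoacetate
Product: 26 (2S)-2-[Dx]pent-4-enoic acid, via dilithium carboxylate-enolate 25 (not isolated)
Conditions: LiN(SiMe3)2 (2.2 equiv), THF, −78 °C; then 24, −78 → −30 °C; 1 M HCl to pH 2
Reagents that add atoms: none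
Why: Seebach self-regeneration of the stereocentre: the dioxolanone enolate is alkylated anti to the tert-butyl group so that CH2CO2t-Bu replaces the former H with retention (quaternary carbon R), while the neighbouring carboxylate keeps its α-C–H from being deprotonated.

Step 17
Reactants: 26 (2S)-2-[Dx]pent-4-enoic acid
Product: 27 methyl (2S)-2-[Dx]pent-4-enoate
Conditions: MeI, KHCO3, DMF, rt
Reagents that add atoms: iodomethane, CI
Why: SN2 O-methylation of the carboxylate under weakly basic conditions cannot epimerise or open the acetal.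

Step 18
Reactants: 27 methyl (2S)-2-[Dx]pent-4-enoate
Product: 28 methyl (2S)-2-[Dx]-4-oxopentanoate
Conditions: PdCl2 (10 mol %), CuCl (50 mol %), O2 (1 atm), DMF/H2O 7:1, rt
Reagents that add atoms: water, O
Why: Tsuji–Wacker oxidation: divalent palladium activates the terminal alkene for Markovnikov attack of water to give the methyl ketone, and CuCl/O2 reoxidise zerovalent palladium.

Step 19
Reactants: 28 methyl (2S)-2-[Dx]-4-oxopentanoate; 8 (4Z,7Z)-trideca-4,7-dienal
Product: 30 methyl (2S,9Z,12Z)-2-[Dx]-6-hydroxy-4-oxooctadeca-9,12-dienoate (both C-6 epimers), via dibutylboron enolate 29 (not isolated)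
Conditions: n-Bu2BOTf (1.3 equiv), i-Pr2NEt (1.6 equiv), CH2Cl2, −78 °C; then 8, −78 → −20 °C; pH 7 buffer, MeOH, 30 % H2O2, 0 °C
Reagents that add atoms: none
Why: boron-mediated aldol addition: soft enolisation takes place only at the ketone and kinetically on the methyl side, and the enol borinate adds to the aldehyde to forge the C7–C8 bond that unites core and lipid chain; the new carbinol centre is removed in the next step.

Step 20
Reactants: 30 methyl (2S,9Z,12Z)-2-[Dx]-6-hydroxy-4-oxooctadeca-9,12-dienoate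
Product: 32 methyl (2S,5E,9Z,12Z)-2-[Dx]-4-oxooctadeca-5,9,12-trienoate, via mesylate 31 (not isolated)
Conditions: MsCl, Et3N (5 equiv), CH2Cl2, 0 °C → rt
Reagents that add atoms: none
Why: mesylation followed by E1cB elimination of the β-mesyloxy ketone gives the thermodynamically preferred E enone, and the amine base is too weak to touch the ester α-centre.

Step 21
Reactants: 32 methyl (2S,5E,9Z,12Z)-2-[Dx]-4-oxooctadeca-5,9,12-trienoate
Product: 33 methyl (2S,4S,5E,9Z,12Z)-2-[Dx]-4-hydroxyoctadeca-5,9,12-trienoate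
Conditions: (R)-2-methyl-CBS-oxazaborolidine (20 mol %), catecholborane (2 equiv), toluene, −78 °C; MeOH then aqueous work-up
Reagents that add atoms: none
Why: Corey–Bakshi–Shibata reduction: the (R)-oxazaborolidine treats the alkenyl group as the large substituent and delivers hydride 1,2 to give the 4S allylic alcohol by reagent control, without reducing esters or alkenes.

Step 22
Reactants: 33 methyl (2S,4S,5E,9Z,12Z)-2-[Dx]-4-hydroxyoctadeca-5,9,12-trienoate
Product: 34 tert-butyl 2-[(2R,4R)-2-tert-butyl-5-oxo-4-[Lac]-1,3-dioxolan-4-yl]acetate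
Conditions: PPTS (cat.), toluene, 60 °C
Reagents that add atoms: none
Why: acid-catalysed lactonisation of the γ-hydroxy methyl ester (5-exo-trig) closes the butyrolactone faster than attack on the neopentyl dioxolanone carbonyl; no stereocentre is touched, so the trans (3S,5S) ring results and any minor C-5 epimer is removed here by chromatography.

Step 23
Reactants: 34 tert-butyl 2-[(2R,4R)-2-tert-butyl-5-oxo-4-[Lac]-1,3-dioxolan-4-yl]acetate
Product: 35 (2R)-4-tert-butoxy-2-hydroxy-4-oxo-2-[Lac]butanoic acid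
Conditions: LiOH (2 equiv), THF/H2O 3:1, 0 °C; then 1 M HCl to pH 2–3, rt
Reagents that add atoms: lithium hydroxide, [Li+].[OH-]
Why: hydroxide cleaves the activated acyl-acetal (releasing pivalaldehyde) much faster than the tert-butyl ester, and any γ-lactone that opens recloses on acidification.

Step 24
Reactants: 35 (2R)-4-tert-butoxy-2-hydroxy-4-oxo-2-[Lac]butanoic acid
Product: 37 (2R)-4-tert-butoxy-4-oxo-2-[Lac]-2-[(triethylsilyl)oxy]butanoic acid, via triethylsilyl ester 36 (not isolated)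
Conditions: Et3SiOTf (2.5 equiv), 2,6-lutidine (4 equiv), CH2Cl2, −78 → 0 °C; then THF/H2O/AcOH, rt
Reagents that add atoms: triethylsilyl trifluoromethanesulfonate, CC[Si](CC)(CC)OS(=O)(=O)C(F)(F)F
Why: the silyl triflate silylates both the acid and the hindered tertiary alcohol, and mild aqueous acid then hydrolyses only the labile silyl ester.

Step 25
Reactants: 37 (2R)-4-tert-butoxy-4-oxo-2-[Lac]-2-[(triethylsilyl)oxy]butanoic acid; 17 tri-tert-butyl (1S,2R)-1-hydroxypropane-1,2,3-tricarboxylate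
Product: 39 tri-tert-butyl (1S,2R)-1-{[(2R)-4-tert-butoxy-4-oxo-2-[Lac]-2-[(triethylsilyl)oxy]butanoyl]oxy}propane-1,2,3-tricarboxylate, via acyl fluoride 38 (not isolated)
Conditions: cyanuric fluoride, pyridine, CH2Cl2, −20 °C → rt; then 17 (1.5 equiv), DMAP (2 equiv), CH2Cl2, rt → 40 °C
Reagents that add atoms: none
Why: acyl fluoride formation followed by DMAP-catalysed acylation: the small, non-enolisable acyl fluoride tolerates the 1,4-related tert-butyl ester (no anhydride formation, as with aspartate tert-butyl ester fluorides) and acylates the secondary alcohol with retention at both partners.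

Step 26
Reactants: 39 tri-tert-butyl (1S,2R)-1-{[(2R)-4-tert-butoxy-4-oxo-2-[Lac]-2-[(triethylsilyl)oxy]butanoyl]oxy}propane-1,2,3-tricarboxylate
Product: 40 (1S,2R)-1-{[(2R)-3-carboxy-2-hydroxy-2-[Lac]propanoyl]oxy}propane-1,2,3-tricarboxylic acid (target)
Conditions: CF3CO2H/CH2Cl2 1:2, H2O (5 equiv), 0 °C → rt; evaporate, reverse-phase HPLC
Reagents that add atoms: none
Why: acidolysis removes the four tert-butyl esters (alkyl–oxygen cleavage) and the silyl ether in one operation without breaking any C–O bond at a stereocentre.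

**Compound list**
1 | (3Z)-non-3-en-1-ol | CCCCC/C=C\CCO | starting material
2 | (3Z)-1-iodonon-3-ene | CCCCC/C=C\CCI | intermediate
3 | [(3Z)-non-3-en-1-yl]triphenylphosphonium iodide | CCCCC/C=C\CC[P+](c1ccccc1)(c1ccccc1)c1ccccc1.[I-] | intermediate
4 | methyl 4-oxobutanoate | COC(=O)CCC=O | starting material
5 | [(3Z)-non-3-en-1-ylidene]triphenylphosphorane (ylide, not isolated) | CCCCC/C=C\CC=P(c1ccccc1)(c1ccccc1)c1ccccc1 | intermediate
6 | methyl (4Z,7Z)-trideca-4,7-dienoate | CCCCC/C=C\C/C=C\CCC(=O)OC | intermediate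
7 | (4Z,7Z)-trideca-4,7-dien-1-ol | CCCCC/C=C\C/C=C\CCCO | intermediate
8 | (4Z,7Z)-trideca-4,7-dienal | CCCCC/C=C\C/C=C\CCC=O | intermediate
9 | (S)-malic acid (L-malic acid) | O[C@@H](CC(=O)O)C(=O)O | starting material
10 | di-tert-butyl (2S)-2-hydroxybutanedioate | O[C@@H](CC(=O)OC(C)(C)C)C(=O)OC(C)(C)C | intermediate
11 | allyl bromide (3-bromoprop-1-ene) | C=CCBr | starting material
12 | dilithium alkoxide-enolate of 10 (chelated, not isolated) | [Li+].[Li+].[O-][C@@H](/C=C(\[O-])OC(C)(C)C)C(=O)OC(C)(C)C | intermediate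
13 | di-tert-butyl (2S,3R)-2-hydroxy-3-(prop-2-en-1-yl)butanedioate | O[C@@H]([C@@H](CC=C)C(=O)OC(C)(C)C)C(=O)OC(C)(C)C | intermediate
14 | di-tert-butyl (2S,3R)-2-[(tert-butyldimethylsilyl)oxy]-3-(prop-2-en-1-yl)butanedioate | CC(C)(C)[Si](C)(C)O[C@@H]([C@@H](CC=C)C(=O)OC(C)(C)C)C(=O)OC(C)(C)C | intermediate
15 | (3R,4S)-3,4-bis(tert-butoxycarbonyl)-4-[(tert-butyldimethylsilyl)oxy]butanoic acid | CC(C)(C)[Si](C)(C)O[C@@H]([C@@H](CC(=O)O)C(=O)OC(C)(C)C)C(=O)OC(C)(C)C | intermediate
16 | tri-tert-butyl (1S,2R)-1-[(tert-butyldimethylsilyl)oxy]propane-1,2,3-tricarboxylate | CC(C)(C)[Si](C)(C)O[C@@H]([C@@H](CC(=O)OC(C)(C)C)C(=O)OC(C)(C)C)C(=O)OC(C)(C)C | intermediate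
17 | tri-tert-butyl (1S,2R)-1-hydroxypropane-1,2,3-tricarboxylate (tri-tert-butyl (2S,3R)-isocitrate) | O[C@@H]([C@@H](CC(=O)OC(C)(C)C)C(=O)OC(C)(C)C)C(=O)OC(C)(C)C | intermediate
18 | (R)-malic acid (D-malic acid) | O[C@H](CC(=O)O)C(=O)O | starting material
19 | diethyl (2R)-2-hydroxybutanedioate | O[C@H](CC(=O)OCC)C(=O)OCC | intermediate
20 | dilithium alkoxide-enolate of 19 (chelated, not isolated) | [Li+].[Li+].[O-][C@H](/C=C(\[O-])OCC)C(=O)OCC | intermediate
21 | diethyl (2R,3S)-2-hydroxy-3-(prop-2-en-1-yl)butanedioate | O[C@H]([C@H](CC=C)C(=O)OCC)C(=O)OCC | intermediate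
22 | (2R,3S)-2-hydroxy-3-(prop-2-en-1-yl)butanedioic acid | O[C@H]([C@H](CC=C)C(=O)O)C(=O)O | intermediate
23 | (2S)-2-[(2R,4R)-2-tert-butyl-5-oxo-1,3-dioxolan-4-yl]pent-4-enoic acid (cis-dioxolanone) | C=CC[C@H](C(=O)O)[C@H]1O[C@@H](C(C)(C)C)OC1=O | intermediate
24 | tert-butyl bromoacetate | CC(C)(C)OC(=O)CBr | starting material
25 | dilithium carboxylate-enolate of 23 (not isolated) | [Li+].[Li+].C=CC[C@H](C(=O)[O-])C1=C([O-])O[C@H](C(C)(C)C)O1 | intermediate
26 | (2S)-2-[(2R,4R)-4-(2-tert-butoxy-2-oxoethyl)-2-tert-butyl-5-oxo-1,3-dioxolan-4-yl]pent-4-enoic acid | C=CC[C@H](C(=O)O)[C@@]1(CC(=O)OC(C)(C)C)O[C@@H](C(C)(C)C)OC1=O | intermediate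
27 | methyl (2S)-2-[(2R,4R)-4-(2-tert-butoxy-2-oxoethyl)-2-tert-butyl-5-oxo-1,3-dioxolan-4-yl]pent-4-enoate | C=CC[C@H](C(=O)OC)[C@@]1(CC(=O)OC(C)(C)C)O[C@@H](C(C)(C)C)OC1=O | intermediate
28 | methyl (2S)-2-[(2R,4R)-4-(2-tert-butoxy-2-oxoethyl)-2-tert-butyl-5-oxo-1,3-dioxolan-4-yl]-4-oxopentanoate | CC(=O)C[C@H](C(=O)OC)[C@@]1(CC(=O)OC(C)(C)C)O[C@@H](C(C)(C)C)OC1=O | intermediate
29 | methyl (2S)-4-[(dibutylboranyl)oxy]-2-[(2R,4R)-4-(2-tert-butoxy-2-oxoethyl)-2-tert-butyl-5-oxo-1,3-dioxolan-4-yl]pent-4-enoate (boron enolate, not isolated) | C=C(OB(CCCC)CCCC)C[C@H](C(=O)OC)[C@@]1(CC(=O)OC(C)(C)C)O[C@@H](C(C)(C)C)OC1=O | intermediate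
30 | methyl (2S,9Z,12Z)-2-[(2R,4R)-4-(2-tert-butoxy-2-oxoethyl)-2-tert-butyl-5-oxo-1,3-dioxolan-4-yl]-6-hydroxy-4-oxooctadeca-9,12-dienoate (C-6 epimers) | CCCCC/C=C\C/C=C\CCC(O)CC(=O)C[C@H](C(=O)OC)[C@@]1(CC(=O)OC(C)(C)C)O[C@@H](C(C)(C)C)OC1=O | intermediate
31 | 6-O-methanesulfonate of 30 (not isolated) | CCCCC/C=C\C/C=C\CCC(OS(C)(=O)=O)CC(=O)C[C@H](C(=O)OC)[C@@]1(CC(=O)OC(C)(C)C)O[C@@H](C(C)(C)C)OC1=O | intermediate
32 | methyl (2S,5E,9Z,12Z)-2-[(2R,4R)-4-(2-tert-butoxy-2-oxoethyl)-2-tert-butyl-5-oxo-1,3-dioxolan-4-yl]-4-oxooctadeca-5,9,12-trienoate | CCCCC/C=C\C/C=C\CC/C=C/C(=O)C[C@H](C(=O)OC)[C@@]1(CC(=O)OC(C)(C)C)O[C@@H](C(C)(C)C)OC1=O | intermediate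
33 | methyl (2S,4S,5E,9Z,12Z)-2-[(2R,4R)-4-(2-tert-butoxy-2-oxoethyl)-2-tert-butyl-5-oxo-1,3-dioxolan-4-yl]-4-hydroxyoctadeca-5,9,12-trienoate | CCCCC/C=C\C/C=C\CC/C=C/[C@@H](O)C[C@H](C(=O)OC)[C@@]1(CC(=O)OC(C)(C)C)O[C@@H](C(C)(C)C)OC1=O | intermediate
34 | tert-butyl 2-[(2R,4R)-2-tert-butyl-5-oxo-4-[(3S,5S)-2-oxo-5-[(1E,5Z,8Z)-tetradeca-1,5,8-trien-1-yl]oxolan-3-yl]-1,3-dioxolan-4-yl]acetate | CCCCC/C=C\C/C=C\CC/C=C/[C@@H]1C[C@@H]([C@@]2(CC(=O)OC(C)(C)C)O[C@@H](C(C)(C)C)OC2=O)C(=O)O1 | intermediate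
35 | (2R)-4-tert-butoxy-2-hydroxy-4-oxo-2-[(3S,5S)-2-oxo-5-[(1E,5Z,8Z)-tetradeca-1,5,8-trien-1-yl]oxolan-3-yl]butanoic acid | CCCCC/C=C\C/C=C\CC/C=C/[C@@H]1C[C@@H]([C@](O)(CC(=O)OC(C)(C)C)C(=O)O)C(=O)O1 | intermediate
36 | triethylsilyl (2R)-4-tert-butoxy-4-oxo-2-[(3S,5S)-2-oxo-5-[(1E,5Z,8Z)-tetradeca-1,5,8-trien-1-yl]oxolan-3-yl]-2-[(triethylsilyl)oxy]butanoate (not isolated) | CCCCC/C=C\C/C=C\CC/C=C/[C@@H]1C[C@@H]([C@](O[Si](CC)(CC)CC)(CC(=O)OC(C)(C)C)C(=O)O[Si](CC)(CC)CC)C(=O)O1 | intermediate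
37 | (2R)-4-tert-butoxy-4-oxo-2-[(3S,5S)-2-oxo-5-[(1E,5Z,8Z)-tetradeca-1,5,8-trien-1-yl]oxolan-3-yl]-2-[(triethylsilyl)oxy]butanoic acid | CCCCC/C=C\C/C=C\CC/C=C/[C@@H]1C[C@@H]([C@](O[Si](CC)(CC)CC)(CC(=O)OC(C)(C)C)C(=O)O)C(=O)O1 | intermediate
38 | tert-butyl (3R)-4-fluoro-4-oxo-3-[(3S,5S)-2-oxo-5-[(1E,5Z,8Z)-tetradeca-1,5,8-trien-1-yl]oxolan-3-yl]-3-[(triethylsilyl)oxy]butanoate (acyl fluoride, not isolated) | CCCCC/C=C\C/C=C\CC/C=C/[C@@H]1C[C@@H]([C@](O[Si](CC)(CC)CC)(CC(=O)OC(C)(C)C)C(F)=O)C(=O)O1 | intermediate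
39 | tri-tert-butyl (1S,2R)-1-{[(2R)-4-tert-butoxy-4-oxo-2-[(3S,5S)-2-oxo-5-[(1E,5Z,8Z)-tetradeca-1,5,8-trien-1-yl]oxolan-3-yl]-2-[(triethylsilyl)oxy]butanoyl]oxy}propane-1,2,3-tricarboxylate | CCCCC/C=C\C/C=C\CC/C=C/[C@@H]1C[C@@H]([C@](O[Si](CC)(CC)CC)(CC(=O)OC(C)(C)C)C(=O)O[C@H](C(=O)OC(C)(C)C)[C@@H](CC(=O)OC(C)(C)C)C(=O)OC(C)(C)C)C(=O)O1 | intermediate
40 | (1S,2R)-1-{[(2R)-3-carboxy-2-hydroxy-2-[(3S,5S)-2-oxo-5-[(1E,5Z,8Z)-tetradeca-1,5,8-trien-1-yl]oxolan-3-yl]propanoyl]oxy}propane-1,2,3-tricarboxylic acid (CNP0327249.2) | CCCCC/C=C\C/C=C\CC/C=C/[C@@H]1C[C@@H]([C@](O)(CC(=O)O)C(=O)O[C@H](C(=O)O)[C@@H](CC(=O)O)C(=O)O)C(=O)O1 | target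

**Step count**
Total: 26 steps. Longest linear sequence: 15 steps (steps 12–26, from D-malic acid); the side chain (steps 1–5) and the isocitrate unit (steps 6–11) are convergent branches.

**Three steps most likely to fail, with fallbacks**

Step 16 (alkylation of the dianion). The dilithium salt may be poorly soluble or alkylate sluggishly next to the branched carboxylate. The fallback sets out from 23, which is first O-methylated (MeI, KHCO3, DMF) to methyl (2S)-2-[(2R,4R)-2-tert-butyl-5-oxo-1,3-dioxolan-4-yl]pent-4-enoate F1. Its mono-enolate is then formed at the more acidic acetal α-position (LiN(SiMe3)2, 1.1 equiv, THF/DMPU, −78 °C) and alkylated with 24 anti to the tert-butyl group. This gives 27 directly, where the route is rejoined.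

Step 19 (boron aldol union). Enolisation could stray to the internal CH2, or the hindered enol borinate could add slowly. The fallback sets out from 28: the kinetic lithium enolate is trapped by internal quench (LiN(i-Pr)2, Me3SiCl, THF, −78 °C) as methyl (2S)-2-[(2R,4R)-4-(2-tert-butoxy-2-oxoethyl)-2-tert-butyl-5-oxo-1,3-dioxolan-4-yl]-4-[(trimethylsilyl)oxy]pent-4-enoate F2. After purification this is used in a Mukaiyama aldol addition to 8 (BF3·OEt2, CH2Cl2, −78 °C), which returns to the route at 30.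

Step 25 (doubly hindered esterification). Acyl transfer to the secondary alcohol may be too slow, or the product may eliminate under base. The fallback makes the C–O bond by SN2 at the isocitrate carbon instead of at the acyl carbon. It sets out from 17, which is inverted by a Mitsunobu reaction (PPh3, DIAD, 4-nitrobenzoic acid, toluene, 0 °C) to tri-tert-butyl (1R,2R)-1-[(4-nitrobenzoyl)oxy]propane-1,2,3-tricarboxylate F3. Mild transesterification (NaN3, MeOH, 40 °C) frees tri-tert-butyl (1R,2R)-1-hydroxypropane-1,2,3-tricarboxylate F4. A second Mitsunobu reaction of this alcohol with acid 37 (PPh3, DIAD, toluene, 0 °C → rt) inverts the carbinol back to S and delivers 39, where the route is rejoined.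

**Further compounds**
F1 | step 16 | methyl (2S)-2-[(2R,4R)-2-tert-butyl-5-oxo-1,3-dioxolan-4-yl]pent-4-enoate | C=CC[C@H](C(=O)OC)[C@H]1O[C@@H](C(C)(C)C)OC1=O
F2 | step 19 | methyl (2S)-2-[(2R,4R)-4-(2-tert-butoxy-2-oxoethyl)-2-tert-butyl-5-oxo-1,3-dioxolan-4-yl]-4-[(trimethylsilyl)oxy]pent-4-enoate | C=C(O[Si](C)(C)C)C[C@H](C(=O)OC)[C@@]1(CC(=O)OC(C)(C)C)O[C@@H](C(C)(C)C)OC1=O
F3 | step 25 | tri-tert-butyl (1R,2R)-1-[(4-nitrobenzoyl)oxy]propane-1,2,3-tricarboxylate | O=C(O[C@@H](C(=O)OC(C)(C)C)[C@@H](CC(=O)OC(C)(C)C)C(=O)OC(C)(C)C)c1ccc(cc1)[N+](=O)[O-]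
F4 | step 25 | tri-tert-butyl (1R,2R)-1-hydroxypropane-1,2,3-tricarboxylate | O[C@@H](C(=O)OC(C)(C)C)[C@@H](CC(=O)OC(C)(C)C)C(=O)OC(C)(C)C
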